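**Retrosynthetic overview**
1. The oxirane is made last, by hydroxyl-directed peracid epoxidation of the 1(10)E,4Z-dienolide.
2. The ten-membered ring and the C6–C7 bond come from an intramolecular allylboration of an allylboronate held in a six-membered C12–O9 lactone onto a C6 Z-enal; that lactone then relactonises to the five-membered 12,6-lactone, freeing 9-OH next to the 8-isobutyrate.
3. The six-membered lactone comes from ring-closing metathesis of a 2-(bromomethyl)acrylate ester of the C9 carbinol, followed by Br-to-Bpin exchange.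
4. The C8–C9 bond and the anti diol monoester come from iridium-catalysed acyloxyallylation of a C9 allylic alcohol with acrolein diisobutyrate.
5. C1–C6, C9, C10, C14, C15 and the 4Z olefin come from nerol. Ring order: six-membered lactone, ten-membered carbocycle, five-membered lactone, oxirane.

Assumption: locants C1–C15 in the text follow germacrane numbering (lactone carbinol C6, ester carbon C8, carbinol C9, epoxide C1/C10), and the SEGPHOS antipode named in step 4 is taken to be the one that gives 8 as drawn (to be confirmed by Mosher analysis and exchanged if not).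

**Route**

Step 1
Reactants: 1 nerol
Product: 2 tert-butyl{[(2Z)-3,7-dimethylocta-2,6-dien-1-yl]oxy}dimethylsilane
Conditions: TBSCl, imidazole, CH2Cl2, 0 °C to rt
Reagents that add atoms: tert-butyldimethylsilyl chloride, CC(C)(C)[Si](C)(C)Cl
Why: Standard silyl ether formation on the primary allylic alcohol, with no stereocentre created and the Z olefin untouched.

Step 2
Reactants: 2 tert-butyl{[(2Z)-3,7-dimethylocta-2,6-dien-1-yl]oxy}dimethylsilane
Product: 3 (2E,6Z)-8-[(tert-butyldimethylsilyl)oxy]-2,6-dimethylocta-2,6-dien-1-ol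
Conditions: SeO2 (0.2 equiv), t-BuOOH (3 equiv), salicylic acid (0.1 equiv), CH2Cl2, rt
Reagents that add atoms: tert-butyl hydroperoxide, CC(C)(C)OO
Why: Selenium dioxide allylic oxidation (Riley oxidation, catalytic variant; ene reaction then [2,3]-sigmatropic shift) attacks the more electron-rich distal olefin at its E methyl group, so the new C9 carbinol is trans to the chain and the C1=C10 bond is E.

Step 3
Reactants: 4 acrolein; 5 isobutyric anhydride
Product: 6 prop-2-ene-1,1-diyl bis(2-methylpropanoate)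
Conditions: FeCl3 (1 mol %), neat, 0 °C to rt
Reagents that add atoms: none
Why: Lewis-acid-catalysed acylal formation (1,1-diacylation of an aldehyde by an anhydride), the reaction that also gives acrolein diacetate.

Step 4
Reactants: 3 (2E,6Z)-8-[(tert-butyldimethylsilyl)oxy]-2,6-dimethylocta-2,6-dien-1-ol; 6 prop-2-ene-1,1-diyl bis(2-methylpropanoate)
Product: 8 (3S,4R,5E,9Z)-11-[(tert-butyldimethylsilyl)oxy]-4-hydroxy-5,9-dimethylundeca-1,5,9-trien-3-yl 2-methylpropanoate, via enal 7 (not isolated)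
Conditions: [Ir(cod)Cl]2 (2.5 mol %), (S)-SEGPHOS (5 mol %), 4-cyano-3-nitrobenzoic acid (10 mol %), K3PO4 (20 mol %), THF, 60 °C
Reagents that add atoms: none
Why: Iridium-catalysed transfer-hydrogenative carbonyl (α-acyloxy)allylation from the alcohol oxidation level (Krische type, established for the dibenzoate acylal and used here with the diisobutyrate so that the C8 ester is installed directly), in which 3 is dehydrogenated to enal 7 and an (E)-σ-(γ-acyloxy)allyl iridium species adds through a closed chair transition state to give the anti C8/C9 relationship, the aldehyde face being fixed by the SEGPHOS ligand (3S,4R).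

Step 5
Reactants: 8 (3S,4R,5E,9Z)-11-[(tert-butyldimethylsilyl)oxy]-4-hydroxy-5,9-dimethylundeca-1,5,9-trien-3-yl 2-methylpropanoate; 9 2-(bromomethyl)prop-2-enoic acid
Product: 10 (3S,4R,5E,9Z)-4-{[2-(bromomethyl)prop-2-enoyl]oxy}-11-[(tert-butyldimethylsilyl)oxy]-5,9-dimethylundeca-1,5,9-trien-3-yl 2-methylpropanoate
Conditions: DIC, DMAP (10 mol %), CH2Cl2, 0 °C
Reagents that add atoms: none
Why: Steglich esterification of the free C9 carbinol at 0 °C, which leaves the neighbouring isobutyrate in place and changes no stereocentre.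

Step 6
Reactants: 10 (3S,4R,5E,9Z)-4-{[2-(bromomethyl)prop-2-enoyl]oxy}-11-[(tert-butyldimethylsilyl)oxy]-5,9-dimethylundeca-1,5,9-trien-3-yl 2-methylpropanoate
Product: 11 (2R,3S)-5-(bromomethyl)-2-[(2E,6Z)-8-[(tert-butyldimethylsilyl)oxy]-6-methylocta-2,6-dien-2-yl]-6-oxo-3,6-dihydro-2H-pyran-3-yl 2-methylpropanoate
Conditions: second-generation Hoveyda–Grubbs catalyst RuCl2(H2IMes)(=CH–C6H4–2-OiPr) (5 mol %), toluene (5 mM), 80 °C
Reagents that add atoms: none
Why: Ring-closing metathesis between the vinyl group and the 1,1-disubstituted acrylate closes the six-membered unsaturated lactone with loss of ethene, the two trisubstituted olefins being inert, and the ring forces C8 and the lactone carbonyl cis on the new C7=C11 bond.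

Step 7
Reactants: 11 (2R,3S)-5-(bromomethyl)-2-[(2E,6Z)-8-[(tert-butyldimethylsilyl)oxy]-6-methylocta-2,6-dien-2-yl]-6-oxo-3,6-dihydro-2H-pyran-3-yl 2-methylpropanoate
Product: 12 (2R,3S)-2-[(2E,6Z)-8-[(tert-butyldimethylsilyl)oxy]-6-methylocta-2,6-dien-2-yl]-6-oxo-5-[(4,4,5,5-tetramethyl-1,3,2-dioxaborolan-2-yl)methyl]-3,6-dihydro-2H-pyran-3-yl 2-methylpropanoate
Conditions: Pd2(dba)3 (2.5 mol %), B2pin2 (1.3 equiv), toluene, 50 °C
Reagents that add atoms: bis(pinacolato)diboron, CC1(C)OB(OC1(C)C)B1OC(C)(C)C(C)(C)O1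
Why: Palladium-catalysed Miyaura-type borylation of the allylic bromide through a π-allyl palladium intermediate delivers boron to the primary terminus, keeping the conjugated endocyclic olefin and giving a 2-(alkoxycarbonyl)allylboronate.

Step 8
Reactants: 12 (2R,3S)-2-[(2E,6Z)-8-[(tert-butyldimethylsilyl)oxy]-6-methylocta-2,6-dien-2-yl]-6-oxo-5-[(4,4,5,5-tetramethyl-1,3,2-dioxaborolan-2-yl)methyl]-3,6-dihydro-2H-pyran-3-yl 2-methylpropanoate
Product: 13 (2R,3S)-2-[(2E,6Z)-8-hydroxy-6-methylocta-2,6-dien-2-yl]-6-oxo-5-[(4,4,5,5-tetramethyl-1,3,2-dioxaborolan-2-yl)methyl]-3,6-dihydro-2H-pyran-3-yl 2-methylpropanoate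
Conditions: PPTS (20 mol %), MeOH, rt
Reagents that add atoms: none
Why: Acid-catalysed methanolysis cleaves the primary allylic TBS ether while the electron-poor allylboronate, the lactone and the isobutyrate survive.

Step 9
Reactants: 13 (2R,3S)-2-[(2E,6Z)-8-hydroxy-6-methylocta-2,6-dien-2-yl]-6-oxo-5-[(4,4,5,5-tetramethyl-1,3,2-dioxaborolan-2-yl)methyl]-3,6-dihydro-2H-pyran-3-yl 2-methylpropanoate
Product: 14 (2R,3S)-2-[(2E,6Z)-6-methyl-8-oxoocta-2,6-dien-2-yl]-6-oxo-5-[(4,4,5,5-tetramethyl-1,3,2-dioxaborolan-2-yl)methyl]-3,6-dihydro-2H-pyran-3-yl 2-methylpropanoate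
Conditions: MnO2 (20 equiv), CH2Cl2, rt; used at once
Reagents that add atoms: none
Why: Heterogeneous MnO2 oxidation of the primary allylic alcohol gives the enal without Z-to-E isomerisation and without touching the allylboronate, which does not add to aldehydes at rt without a catalyst.

Step 10
Reactants: 14 (2R,3S)-2-[(2E,6Z)-6-methyl-8-oxoocta-2,6-dien-2-yl]-6-oxo-5-[(4,4,5,5-tetramethyl-1,3,2-dioxaborolan-2-yl)methyl]-3,6-dihydro-2H-pyran-3-yl 2-methylpropanoate
Product: 17 (6R,7S,8S,9R)-9-hydroxy-8-(2-methylpropanoyloxy)germacra-1(10)E,4Z,11(13)-trien-12,6-olide, via bridged delta-lactone borate 15 (not isolated), via gamma-lactone borate 16 (not isolated)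
Conditions: Sc(OTf)3 (20 mol %), 4 Å MS, toluene (1 mM, slow addition of 14), −20 to 25 °C; then aq. NaHCO3
Reagents that add atoms: none
Why: Proposed new method: a Sc(OTf)3-catalysed intramolecular allylboration of a lactone-embedded 2-(alkoxycarbonyl)allylboronate onto the tethered Z-enal followed in the same flask by relactonisation, in which the Lewis acid binds a pinacol oxygen and raises the electrophilicity of boron, the six-membered lactone locks the allyl unit with C8 trans to CH2B so that the Zimmerman–Traxler chair with the enal substituent equatorial gives the 6,7-anti adduct (6R), the tether from C9 can only reach the C7 face syn to C10 and anti to the C8 ester (7S), and the O6 borate of 15 then attacks the strained bridged lactone carbonyl (5-exo-trig) to give the five-membered 12,6-lactone 16 whose O9 stays masked as the borate until work-up; the closest known reactions are the Lewis-acid-catalysed intermolecular additions of 2-(alkoxycarbonyl)allylboronates to aldehydes that give α-methylene-γ-butyrolactones, macrocyclic Barbier allylations of 2-(bromomethyl)acrylates, and the relactonisation of germacranolides.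

Step 11
Reactants: 17 (6R,7S,8S,9R)-9-hydroxy-8-(2-methylpropanoyloxy)germacra-1(10)E,4Z,11(13)-trien-12,6-olide
Product: 18 (1R,6R,7S,8S,9S,10R)-1,10-epoxy-9-hydroxy-8-(2-methylpropanoyloxy)germacra-4Z,11(13)-dien-12,6-olide (CNP0110853.2)
Conditions: mCPBA (1.1 equiv), NaHCO3 (solid buffer), CH2Cl2, −20 to 0 °C
Reagents that add atoms: meta-chloroperoxybenzoic acid, OOC(=O)c1cccc(Cl)c1
Why: Prilezhaev epoxidation with Henbest hydroxyl direction, in which only the 1(10) olefin is electron-rich and flanked by a free hydroxyl (the 4,5 olefin is deactivated by the allylic lactone oxygen and the exo-methylene is electron-poor) and the peracid attacks its exposed outer face, where the 9-OH lies when H9 eclipses the olefin, giving the threo (1R,10R) epoxide.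

**Compound list**
1 | nerol, (2Z)-3,7-dimethylocta-2,6-dien-1-ol | CC(C)=CCC/C(C)=C\CO | starting material
2 | tert-butyl{[(2Z)-3,7-dimethylocta-2,6-dien-1-yl]oxy}dimethylsilane | CC(C)=CCC/C(C)=C\CO[Si](C)(C)C(C)(C)C | intermediate
3 | (2E,6Z)-8-[(tert-butyldimethylsilyl)oxy]-2,6-dimethylocta-2,6-dien-1-ol | OC/C(C)=C/CC/C(C)=C\CO[Si](C)(C)C(C)(C)C | intermediate
4 | acrolein (prop-2-enal) | C=CC=O | starting material
5 | isobutyric anhydride (2-methylpropanoic anhydride) | CC(C)C(=O)OC(=O)C(C)C | starting material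
6 | prop-2-ene-1,1-diyl bis(2-methylpropanoate) | C=CC(OC(=O)C(C)C)OC(=O)C(C)C | intermediate
7 | (2E,6Z)-8-[(tert-butyldimethylsilyl)oxy]-2,6-dimethylocta-2,6-dienal | O=C/C(C)=C/CC/C(C)=C\CO[Si](C)(C)C(C)(C)C | intermediate
8 | (3S,4R,5E,9Z)-11-[(tert-butyldimethylsilyl)oxy]-4-hydroxy-5,9-dimethylundeca-1,5,9-trien-3-yl 2-methylpropanoate | C=C[C@H](OC(=O)C(C)C)[C@H](O)/C(C)=C/CC/C(C)=C\CO[Si](C)(C)C(C)(C)C | intermediate
9 | 2-(bromomethyl)prop-2-enoic acid | C=C(CBr)C(=O)O | starting material
10 | (3S,4R,5E,9Z)-4-{[2-(bromomethyl)prop-2-enoyl]oxy}-11-[(tert-butyldimethylsilyl)oxy]-5,9-dimethylundeca-1,5,9-trien-3-yl 2-methylpropanoate | C=C[C@H](OC(=O)C(C)C)[C@H](OC(=O)C(=C)CBr)/C(C)=C/CC/C(C)=C\CO[Si](C)(C)C(C)(C)C | intermediate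
11 | (2R,3S)-5-(bromomethyl)-2-[(2E,6Z)-8-[(tert-butyldimethylsilyl)oxy]-6-methylocta-2,6-dien-2-yl]-6-oxo-3,6-dihydro-2H-pyran-3-yl 2-methylpropanoate | BrCC1=C[C@H](OC(=O)C(C)C)[C@@H](/C(C)=C/CC/C(C)=C\CO[Si](C)(C)C(C)(C)C)OC1=O | intermediate
12 | (2R,3S)-2-[(2E,6Z)-8-[(tert-butyldimethylsilyl)oxy]-6-methylocta-2,6-dien-2-yl]-6-oxo-5-[(4,4,5,5-tetramethyl-1,3,2-dioxaborolan-2-yl)methyl]-3,6-dihydro-2H-pyran-3-yl 2-methylpropanoate | CC1(C)OB(CC2=C[C@H](OC(=O)C(C)C)[C@@H](/C(C)=C/CC/C(C)=C\CO[Si](C)(C)C(C)(C)C)OC2=O)OC1(C)C | intermediate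
13 | (2R,3S)-2-[(2E,6Z)-8-hydroxy-6-methylocta-2,6-dien-2-yl]-6-oxo-5-[(4,4,5,5-tetramethyl-1,3,2-dioxaborolan-2-yl)methyl]-3,6-dihydro-2H-pyran-3-yl 2-methylpropanoate | CC1(C)OB(CC2=C[C@H](OC(=O)C(C)C)[C@@H](/C(C)=C/CC/C(C)=C\CO)OC2=O)OC1(C)C | intermediate
14 | (2R,3S)-2-[(2E,6Z)-6-methyl-8-oxoocta-2,6-dien-2-yl]-6-oxo-5-[(4,4,5,5-tetramethyl-1,3,2-dioxaborolan-2-yl)methyl]-3,6-dihydro-2H-pyran-3-yl 2-methylpropanoate | CC1(C)OB(CC2=C[C@H](OC(=O)C(C)C)[C@@H](/C(C)=C/CC/C(C)=C\C=O)OC2=O)OC1(C)C | intermediate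
15 | (6R,7S,8S,9R)-8-(2-methylpropanoyloxy)-6-[(4,4,5,5-tetramethyl-1,3,2-dioxaborolan-2-yl)oxy]germacra-1(10)E,4Z,11(13)-trien-12,9-olide (bridged six-membered lactone, bicyclo[7.3.1] skeleton) | C=C1C(=O)O[C@@H]2/C(C)=C/CC/C(C)=C\[C@@H](OB3OC(C)(C)C(C)(C)O3)[C@H]1[C@@H]2OC(=O)C(C)C | intermediate
16 | (6R,7S,8S,9R)-8-(2-methylpropanoyloxy)-9-[(4,4,5,5-tetramethyl-1,3,2-dioxaborolan-2-yl)oxy]germacra-1(10)E,4Z,11(13)-trien-12,6-olide | C=C1C(=O)O[C@@H]2/C=C(/C)CC/C=C(\C)[C@@H](OB3OC(C)(C)C(C)(C)O3)[C@@H](OC(=O)C(C)C)[C@@H]12 | intermediate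
17 | (6R,7S,8S,9R)-9-hydroxy-8-(2-methylpropanoyloxy)germacra-1(10)E,4Z,11(13)-trien-12,6-olide, also (3aS,4S,5R,6E,10Z,11aR)-5-hydroxy-6,10-dimethyl-3-methylidene-2-oxo-2,3,3a,4,5,8,9,11a-octahydrocyclodeca[b]furan-4-yl 2-methylpropanoate | C=C1C(=O)O[C@@H]2/C=C(/C)CC/C=C(\C)[C@@H](O)[C@@H](OC(=O)C(C)C)[C@@H]12 | intermediate
18 | (1R,6R,7S,8S,9S,10R)-1,10-epoxy-9-hydroxy-8-(2-methylpropanoyloxy)germacra-4Z,11(13)-dien-12,6-olide (CNP0110853.2) | C=C1C(=O)O[C@@H]2/C=C(/C)CC[C@H]3O[C@]3(C)[C@@H](O)[C@@H](OC(=O)C(C)C)[C@@H]12 | target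

**Step count**
Total steps: 11. Longest linear sequence: 10 (nerol 1 to 18 through steps 1, 2 and 4–11; step 3 is a one-step side branch).

**Three steps most likely to fail**

Step 10 (the new allylboration–relactonisation). Likely failure modes are 1,4-elimination of the C8 isobutyrate to a 2-pyranone, a boat transition state that erodes the C6 configuration, and oligomerisation. The fallback uses known chemistry, sets out from 11 and comes back to the route at 17. The bromide 11 is not borylated. PPTS in MeOH removes the silyl group to give the bromo lactone alcohol F3, and MnO2 in CH2Cl2 gives the bromo lactone enal F4. Slow addition of F4 to CrCl2 (divalent chromium chloride, 6 equiv) in THF/DMF at 2 mM then effects a stoichiometric Nozaki–Hiyama (Barbier) macrocyclisation, the known way to close ten-membered germacranolide rings from 2-(bromomethyl)acrylates and aldehydes. This gives, after aqueous work-up, the bridged hydroxy lactone F5, with the same ring-locked allyl geometry and chair transition state. Catalytic DBU in CH2Cl2 at 0 °C relactonises F5 to 17.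

Step 4 (acyloxyallylation with the isobutyrate donor on a hindered enal; acyl migration and the sense of induction must be checked). The fallback sets out from 3 and comes back at 8. MnO2 oxidises 3 to the enal 7, isolated this time. Addition of 7 at −78 °C to [(E)-γ-(diisopropylamino)dimethylsilylallyl]diisopinocampheylborane gives the anti hydroxy allylsilane F1 (E-allylborane, closed chair). The borane is made from allyl(diisopropylamino)dimethylsilane, n-BuLi/TMEDA, Ipc2BOMe of the antipode that gives 4R, and BF3·OEt2. Tamao oxidation of F1 (KF, KHCO3, H2O2, THF/MeOH, retention at C3) gives the anti diol F2. Regioselective acylation of the less hindered C3 carbinol with isobutyric anhydride 5 and 2,4,6-collidine in CH2Cl2 at −40 °C gives 8; the C4 hydroxyl is shielded by the trisubstituted olefin, and the minor regioisomer is recycled to F2 by methanolysis.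

Step 11 (facial selectivity of the last epoxidation depends on the ring conformer). The fallback sets out from 17 and comes back at 18. It replaces substrate control by reagent control: Shi epoxidation with the fructose-derived ketone antipode matched to the (1R,10R) face, Oxone (2KHSO5·KHSO4·K2SO4), NaHCO3, MeCN/dimethoxymethane/H2O, 0 °C. The chiral dioxirane epoxidises E-trisubstituted olefins with its own facial preference and leaves the electron-poor exo-methylene alone. This fallback makes no new compound (F0).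

**Further compounds**
F1 | step 4 | (3S,4R,5E,9Z)-11-[(tert-butyldimethylsilyl)oxy]-3-[(diisopropylamino)dimethylsilyl]-5,9-dimethylundeca-1,5,9-trien-4-ol | C=C[C@H]([Si](C)(C)N(C(C)C)C(C)C)[C@H](O)/C(C)=C/CC/C(C)=C\CO[Si](C)(C)C(C)(C)C
F2 | step 4 | (3S,4R,5E,9Z)-11-[(tert-butyldimethylsilyl)oxy]-5,9-dimethylundeca-1,5,9-triene-3,4-diol | C=C[C@H](O)[C@H](O)/C(C)=C/CC/C(C)=C\CO[Si](C)(C)C(C)(C)C
F3 | step 10 | (2R,3S)-5-(bromomethyl)-2-[(2E,6Z)-8-hydroxy-6-methylocta-2,6-dien-2-yl]-6-oxo-3,6-dihydro-2H-pyran-3-yl 2-methylpropanoate | BrCC1=C[C@H](OC(=O)C(C)C)[C@@H](/C(C)=C/CC/C(C)=C\CO)OC1=O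
F4 | step 10 | (2R,3S)-5-(bromomethyl)-2-[(2E,6Z)-6-methyl-8-oxoocta-2,6-dien-2-yl]-6-oxo-3,6-dihydro-2H-pyran-3-yl 2-methylpropanoate | BrCC1=C[C@H](OC(=O)C(C)C)[C@@H](/C(C)=C/CC/C(C)=C\C=O)OC1=O
F5 | step 10 | (6R,7S,8S,9R)-6-hydroxy-8-(2-methylpropanoyloxy)germacra-1(10)E,4Z,11(13)-trien-12,9-olide (bridged six-membered lactone) | C=C1C(=O)O[C@@H]2/C(C)=C/CC/C(C)=C\[C@@H](O)[C@H]1[C@@H]2OC(=O)C(C)C
F0 | step 11 | none | none
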